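**Plan** (chroman-2-one numbering O1, C2, C3, C4, C4a, C5–C8, C8a; ring A = benzo ring, ring B = 4-hydroxyphenyl, ring C = lactone)
Retrosynthesis: once the helper groups are removed, ring C is cut at C3–C4 and at O1–C8a. This gives an acetic acid C,O-dinucleophile and a ring A/ring B unit that is electrophilic at C4 and at C8a. C4–C4a and C8–acyl are then cut back to 1-fluoro-3,5-dimethoxybenzene.
Enabling feature: C4 is the para-benzylic carbon of the ring B phenol and can be raised to a para-quinone methide. C8a lies ortho to both the C8 ketone and C4a, which carries that quinone methide carbon. A fluorine placed on C8a is therefore doubly activated toward displacement by a carboxylate oxygen.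
Forward: ring A is acylated at C8, benzylated at C4a with the ring B unit, and dehydrogenated to the quinone methide. One [3+3] cascade with Me3SiCH2CO2SiMe3 then closes ring C, forming O1–C8a first and C3–C4 second.
Helpers: F on C8a leaves in the cascade. Two tert-butyl groups on ring B make the quinone methide isolable, and two O-methyl groups protect ring A. AlCl3/toluene and then BBr3 remove them.
Stereochemistry: C4 is the only stereocentre. It is set in the ring-closing 1,6-addition by the chiral quaternary ammonium counter-ion of the tethered ester enolate.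

Key step: step 4

Assumption: one of the two pseudoenantiomeric cinchona-derived cations is taken to favour (4S), and its salt is the one chosen.

**Step 1**
Reactants: 1 1-fluoro-3,5-dimethoxybenzene; 2 3-phenylpropanoyl chloride
Product: 3 1-(2-fluoro-4,6-dimethoxyphenyl)-3-phenylpropan-1-one
Conditions: AlCl3 (1.1 equiv), CH2Cl2, 0 °C; cold 1 M HCl
Reagents that add atoms: none
Why: Friedel–Crafts acylation should go to the position para to one methoxy group, ortho to the other and next to the small fluorine, because the site between the two methoxy groups is more crowded, and the acyl group prevents a second acylation.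

**Step 2**
Reactants: 3 1-(2-fluoro-4,6-dimethoxyphenyl)-3-phenylpropan-1-one; 4 3,5-di-tert-butyl-4-hydroxybenzyl alcohol
Product: 5 1-{3-[(3,5-di-tert-butyl-4-hydroxyphenyl)methyl]-2-fluoro-4,6-dimethoxyphenyl}-3-phenylpropan-1-one
Conditions: MeSO3H (0.5 equiv), CH2Cl2, 0 °C → rt
Reagents that add atoms: none
Why: Friedel–Crafts benzylation, in which acid ionises 4 to the 4-hydroxybenzyl cation, and this should attack the future C4a (ortho to one methoxy group, para to the other, flanked only by F and OMe) in preference to the more crowded C6.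

**Step 3**
Reactants: 5 1-{3-[(3,5-di-tert-butyl-4-hydroxyphenyl)methyl]-2-fluoro-4,6-dimethoxyphenyl}-3-phenylpropan-1-one
Product: 6 2,6-di-tert-butyl-4-{[2-fluoro-4,6-dimethoxy-3-(3-phenylpropanoyl)phenyl]methylidene}cyclohexa-2,5-dien-1-one
Conditions: DDQ (1.1 equiv), dry CH2Cl2, rt; filter
Reagents that add atoms: none
Why: dehydrogenation of a 4-benzyl-2,6-di-tert-butylphenol (hydride abstraction from the doubly benzylic CH2, then loss of the phenol proton) is the classical neutral route to an isolable para-quinone methide, and the absence of base or amine spares the activated C–F bond.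

**Step 4**
Reactants: 6 2,6-di-tert-butyl-4-{[2-fluoro-4,6-dimethoxy-3-(3-phenylpropanoyl)phenyl]methylidene}cyclohexa-2,5-dien-1-one; 7 trimethylsilyl 2-(trimethylsilyl)acetate
Product: 10 (4S)-4-(3,5-di-tert-butyl-4-hydroxyphenyl)-5,7-dimethoxy-8-(3-phenylpropanoyl)-3,4-dihydro-2H-chromen-2-one, via aryl silylacetate quinone methide 8 (not isolated), via O-silyl lactone 9 (not isolated)
Conditions: 7 (1.3 equiv), O-allyl-N-(9-anthracenylmethyl)cinchoninium or -cinchonidinium bifluoride (10 mol%, pseudoenantiomer giving the 4S lactone), toluene/CH2Cl2, 4 Å molecular sieves, −20 °C → rt; then 1 M HCl, THF, rt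
Reagents that add atoms: none
Why: Proposed new method: fluoride from the catalyst cleaves the labile O–Si bond of 7, and the ammonium carboxylate adds through oxygen to C8a of 6 in an addition–elimination whose σ-adduct is unusually stabilised, because the charge runs into the C8 ketone and, through C4a=C4, into ring B, which becomes an aromatic phenoxide, so that loss of fluoride gives aryl ester 8 with the quinone methide restored (O1–C8a bond). The C–Si bond, inert while it sits next to a carboxylate, is now alpha to an activated aryl ester and is cut by the fluoride just released (or by carboxylate), and the resulting ester enolate adds through C3 to C4 in a 1,6-conjugate addition that rearomatises ring B (C3–C4 bond), after which the hindered phenoxide takes Me3Si from the next molecule of 7 and carries the chain, giving 9. The closest known reaction types are the tandem C-benzylation/O-arylation of 2-halobenzyl halides with 1,3-dicarbonyl compounds to 4H-chromenes, the Mukaiyama–Michael/lactonisation relay run by chiral quaternary ammonium fluorides or phenoxides, and the phase-transfer-catalysed asymmetric 1,6-addition of malonates to para-quinone methides; new here are a carboxylate as the oxygen nucleophile, the quinone methide as activator of the C–F bond, and the fluoride-gated unmasking of the carbon nucleophile. Ring C closes in the C–C step as a 6-exo-trig attack, since the C4=C1' bond that is broken (C1' = ring B carbon) lies outside the new ring, whereas the O1–C8a step is intermolecular. C4 is the only new stereocentre: ring A is twisted out of the quinone methide plane by its two ortho substituents, so the tethered enolate lies over one face of C4 in each of two rapidly interconverting enantiomeric twist conformers, and the chiral ammonium cation paired with the enolate selects the conformer that leads to (S). The step needs oxygen-before-carbon order, attack at C8a instead of C4, C5 or C7, and closure on C4 instead of the C8 ketone: the silyl mask keeps carbon silent until the ester exists, carboxylate addition at C4 is reversible, fluoride is the only good leaving group on ring A, and the aldol at the hindered ketone is reversible whereas the 1,6-addition is driven by aromatisation.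

**Step 5**
Reactants: 10 (4S)-4-(3,5-di-tert-butyl-4-hydroxyphenyl)-5,7-dimethoxy-8-(3-phenylpropanoyl)-3,4-dihydro-2H-chromen-2-one
Product: 11 (4S)-7-hydroxy-4-(4-hydroxyphenyl)-5-methoxy-8-(3-phenylpropanoyl)-3,4-dihydro-2H-chromen-2-one
Conditions: AlCl3 (10 equiv), toluene, rt → 40 °C; cold 1 M HCl
Reagents that add atoms: none
Why: retro-Friedel–Crafts transfer of both tert-butyl groups to toluene is the standard way to remove these helpers from quinone methide adducts, it is accompanied by chelation-assisted cleavage of the methyl ether ortho to the ketone (any 7-O-methyl material left converges in step 6), and no bond at C4 is involved, so the configuration should be retained.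

**Step 6**
Reactants: 11 (4S)-7-hydroxy-4-(4-hydroxyphenyl)-5-methoxy-8-(3-phenylpropanoyl)-3,4-dihydro-2H-chromen-2-one
Product: 12 (4S)-5,7-dihydroxy-4-(4-hydroxyphenyl)-8-(3-phenylpropanoyl)-3,4-dihydro-2H-chromen-2-one
Conditions: BBr3 (4 equiv), CH2Cl2, −78 → 0 °C; ice water, rapid extraction
Reagents that add atoms: none
Why: Lewis-acid cleavage of the last aryl methyl ether with BBr3 is routine on methoxy-dihydrocoumarins, and the low temperature and short cold work-up are chosen to keep the lactone acyl group on O1 and stop it migrating to the newly freed O5.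

**Compound list**
1 | 1-fluoro-3,5-dimethoxybenzene | COc1cc(F)cc(OC)c1 | starting material
2 | 3-phenylpropanoyl chloride | O=C(Cl)CCc1ccccc1 | starting material
3 | 1-(2-fluoro-4,6-dimethoxyphenyl)-3-phenylpropan-1-one | COc1cc(F)c(C(=O)CCc2ccccc2)c(OC)c1 | intermediate
4 | 3,5-di-tert-butyl-4-hydroxybenzyl alcohol | OCc1cc(C(C)(C)C)c(O)c(C(C)(C)C)c1 | starting material
5 | 1-{3-[(3,5-di-tert-butyl-4-hydroxyphenyl)methyl]-2-fluoro-4,6-dimethoxyphenyl}-3-phenylpropan-1-one | COc1cc(OC)c(C(=O)CCc2ccccc2)c(F)c1Cc1cc(C(C)(C)C)c(O)c(C(C)(C)C)c1 | intermediate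
6 | 2,6-di-tert-butyl-4-{[2-fluoro-4,6-dimethoxy-3-(3-phenylpropanoyl)phenyl]methylidene}cyclohexa-2,5-dien-1-one | COc1cc(OC)c(C(=O)CCc2ccccc2)c(F)c1C=C1C=C(C(C)(C)C)C(=O)C(C(C)(C)C)=C1 | intermediate
7 | trimethylsilyl 2-(trimethylsilyl)acetate | C[Si](C)(C)CC(=O)O[Si](C)(C)C | starting material
8 | 2-[(3,5-di-tert-butyl-4-oxocyclohexa-2,5-dien-1-ylidene)methyl]-3,5-dimethoxy-6-(3-phenylpropanoyl)phenyl 2-(trimethylsilyl)acetate | COc1cc(OC)c(C(=O)CCc2ccccc2)c(OC(=O)C[Si](C)(C)C)c1C=C1C=C(C(C)(C)C)C(=O)C(C(C)(C)C)=C1 | intermediate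
9 | (4S)-4-[3,5-di-tert-butyl-4-(trimethylsilyloxy)phenyl]-5,7-dimethoxy-8-(3-phenylpropanoyl)-3,4-dihydro-2H-chromen-2-one | O=C1C[C@@H](c2cc(C(C)(C)C)c(O[Si](C)(C)C)c(C(C)(C)C)c2)c2c(OC)cc(OC)c(C(=O)CCc3ccccc3)c2O1 | intermediate
10 | (4S)-4-(3,5-di-tert-butyl-4-hydroxyphenyl)-5,7-dimethoxy-8-(3-phenylpropanoyl)-3,4-dihydro-2H-chromen-2-one | O=C1C[C@@H](c2cc(C(C)(C)C)c(O)c(C(C)(C)C)c2)c2c(OC)cc(OC)c(C(=O)CCc3ccccc3)c2O1 | intermediate
11 | (4S)-7-hydroxy-4-(4-hydroxyphenyl)-5-methoxy-8-(3-phenylpropanoyl)-3,4-dihydro-2H-chromen-2-one | O=C1C[C@@H](c2ccc(O)cc2)c2c(OC)cc(O)c(C(=O)CCc3ccccc3)c2O1 | intermediate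
12 | (4S)-5,7-dihydroxy-4-(4-hydroxyphenyl)-8-(3-phenylpropanoyl)-3,4-dihydro-2H-chromen-2-one | O=C1C[C@@H](c2ccc(O)cc2)c2c(O)cc(O)c(C(=O)CCc3ccccc3)c2O1 | target

Total step count: 6. Longest linear sequence: 6.

**Steps most likely to fail**

Step 4. Three things may go wrong. The C–Si bond of 7 may be cleaved too early, giving an intermolecular carbon-first 1,6-addition that leaves the fluoride in place. Displacement at C8a may be slow. Facial selectivity in the ring closure may be poor. The fallback uses known chemistry, sets out from 6 and comes back at 10.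
- Phase-transfer-catalysed asymmetric 1,6-conjugate addition of di-tert-butyl malonate to 6 (N-(9-anthracenylmethyl)cinchoninium or -cinchonidinium chloride according to the required handedness, Cs2CO3, toluene, −20 °C) should give di-tert-butyl 2-{(S)-(3,5-di-tert-butyl-4-hydroxyphenyl)[2-fluoro-4,6-dimethoxy-3-(3-phenylpropanoyl)phenyl]methyl}propanedioate F1.
- CF3CO2H in CH2Cl2, then heating in toluene (ester cleavage and decarboxylation), should give (3S)-3-(3,5-di-tert-butyl-4-hydroxyphenyl)-3-[2-fluoro-4,6-dimethoxy-3-(3-phenylpropanoyl)phenyl]propanoic acid F2.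
- KOH in DMSO–H2O at 90 °C under argon replaces the ketone-activated fluoride by hydroxide (SNAr) to give (3S)-3-(3,5-di-tert-butyl-4-hydroxyphenyl)-3-[2-hydroxy-4,6-dimethoxy-3-(3-phenylpropanoyl)phenyl]propanoic acid F3. This closes to 10 with catalytic TsOH in warm toluene.

Step 5. The C4–C4a bond may be cleaved by a retro-Friedel–Crafts reaction, with erosion of configuration. The lactone may also open in a Fries-type reaction or migrate under prolonged exposure to AlCl3. The fallback avoids the tert-butyl helpers altogether, sets out from 3 and comes back at 12.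
- KOH in DMSO–H2O at 90 °C turns 3 into 1-(2-hydroxy-4,6-dimethoxyphenyl)-3-phenylpropan-1-one F4.
- Propiolic acid, Pd(OAc)2 and CF3CO2H at rt (hydroarylation and lactonisation ortho to the phenol) give 5,7-dimethoxy-8-(3-phenylpropanoyl)-2H-chromen-2-one F5.
- Hayashi–Miyaura addition of 4-methoxyphenylboronic acid (Rh(acac)(C2H4)2, the SEGPHOS enantiomer that gives (S), dioxane–H2O, 60 °C) gives (4S)-5,7-dimethoxy-4-(4-methoxyphenyl)-8-(3-phenylpropanoyl)-3,4-dihydro-2H-chromen-2-one F6.
- BBr3 in CH2Cl2 (−78 → 0 °C) cleaves all three methyl ethers to give 12.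

Step 2. Alkylation of the acyl-deactivated ring may be sluggish, attack may occur at C6, and 4 may self-condense. The fallback brings in C4 as a formyl carbon, sets out from 3 and comes back at 6.
- Rieche formylation (Cl2CHOMe, TiCl4, CH2Cl2, 0 °C) gives 2-fluoro-4,6-dimethoxy-3-(3-phenylpropanoyl)benzaldehyde F7.
- The dilithio species made from 4-bromo-2,6-di-tert-butylphenol and n-BuLi (2.1 equiv, THF, −78 °C) adds to the aldehyde to give racemic 1-{3-[(3,5-di-tert-butyl-4-hydroxyphenyl)(hydroxy)methyl]-2-fluoro-4,6-dimethoxyphenyl}-3-phenylpropan-1-one F8.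
- Catalytic TsOH in CH2Cl2 dehydrates F8 to 6.

**Further compounds**
F1 | step 4 | di-tert-butyl 2-{(S)-(3,5-di-tert-butyl-4-hydroxyphenyl)[2-fluoro-4,6-dimethoxy-3-(3-phenylpropanoyl)phenyl]methyl}propanedioate | CC(C)(C)OC(=O)C(C(=O)OC(C)(C)C)[C@@H](c1cc(C(C)(C)C)c(O)c(C(C)(C)C)c1)c1c(OC)cc(OC)c(C(=O)CCc2ccccc2)c1F
F2 | step 4 | (3S)-3-(3,5-di-tert-butyl-4-hydroxyphenyl)-3-[2-fluoro-4,6-dimethoxy-3-(3-phenylpropanoyl)phenyl]propanoic acid | OC(=O)C[C@@H](c1cc(C(C)(C)C)c(O)c(C(C)(C)C)c1)c1c(OC)cc(OC)c(C(=O)CCc2ccccc2)c1F
F3 | step 4 | (3S)-3-(3,5-di-tert-butyl-4-hydroxyphenyl)-3-[2-hydroxy-4,6-dimethoxy-3-(3-phenylpropanoyl)phenyl]propanoic acid | OC(=O)C[C@@H](c1cc(C(C)(C)C)c(O)c(C(C)(C)C)c1)c1c(OC)cc(OC)c(C(=O)CCc2ccccc2)c1O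
F4 | step 5 | 1-(2-hydroxy-4,6-dimethoxyphenyl)-3-phenylpropan-1-one | COc1cc(O)c(C(=O)CCc2ccccc2)c(OC)c1
F5 | step 5 | 5,7-dimethoxy-8-(3-phenylpropanoyl)-2H-chromen-2-one | O=C1C=Cc2c(OC)cc(OC)c(C(=O)CCc3ccccc3)c2O1
F6 | step 5 | (4S)-5,7-dimethoxy-4-(4-methoxyphenyl)-8-(3-phenylpropanoyl)-3,4-dihydro-2H-chromen-2-one | O=C1C[C@@H](c2ccc(OC)cc2)c2c(OC)cc(OC)c(C(=O)CCc3ccccc3)c2O1
F7 | step 2 | 2-fluoro-4,6-dimethoxy-3-(3-phenylpropanoyl)benzaldehyde | COc1cc(OC)c(C(=O)CCc2ccccc2)c(F)c1C=O
F8 | step 2 | 1-{3-[(3,5-di-tert-butyl-4-hydroxyphenyl)(hydroxy)methyl]-2-fluoro-4,6-dimethoxyphenyl}-3-phenylpropan-1-one (racemic) | COc1cc(OC)c(C(=O)CCc2ccccc2)c(F)c1C(O)c1cc(C(C)(C)C)c(O)c(C(C)(C)C)c1
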